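**Retrosynthetic overview** (numbering: C1 acyl bridgehead, C2–C4 enolised dione, C5 prenyl bridgehead, C6 CH2, C7 CH(prenyl), C8 CMe2, C9 bridging C=O, C1'–C3' the prenyl carbons on C7; ring A = C1‑C8‑C7‑C6‑C5‑C9, ring B = C1‑C2‑C3‑C4‑C5‑C9)
1. Target ⇐ O‑demethylation/desilylation, bridgehead C1 acylation with (R)‑2‑methylbutanoyl chloride and C3 hydroxyalkylation (2,2‑dimethyloxetane) of a bicyclo[3.3.1]nonane vinylogous methyl ester.
2. Bicycle ⇐ ring A closed last through C6–C7: a temporary CH2–CHO arm on quaternary C5 (C6 is its α‑carbon) adds, as an enaminyl radical cation, to the terminus C7 of a 1,1‑dimethylbutadienyl arm on C1; the allyl radical ends as the C7 prenyl group and the formyl group is then removed with rhodium.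
3. Enabling feature: C6 is a CH2 on the quaternary C5, and C7 is a CH that carries a prenyl group beside the gem‑dimethyl C8; they are the ends of two cis‑1,3 arms across the C9 carbonyl of ring B, and C1–H (between C9=O and the vinylogous ester) is labile, so only C5 has to be set beforehand.
4. Ring B ⇐ vinylogous Dieckmann closure (C1–C9) of a β‑methoxy enone onto a γ‑butyrolactone; pieces: (S)‑3‑acetyl‑3‑prenylbutyrolactone (chiral‑enamine alkylation of α‑acetylbutyrolactone) and (E)‑3,3,7‑trimethylocta‑4,6‑dienoic acid (phorone: Luche reduction, Johnson–Claisen).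
5. Ring order: ring B (step 8), then ring A (step 10).

Key step: step 10

Assumptions: the face selected in the chiral‑enamine alkylation of step 5 depends on solvent and additive, and the variant that gives the (S)‑configured acetyl lactone is taken (the L‑valine ester is the equivalent alternative); (R)‑2‑methylbutanoic acid is taken as a catalogue compound.

Step 1
Reactants: 1 phorone (2,6‑dimethylhepta‑2,5‑dien‑4‑one)
Product: 2 2,6‑dimethylhepta‑2,5‑dien‑4‑ol
Conditions: NaBH4, CeCl3·7H2O, MeOH, 0 °C
Reagents that add atoms: none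
Why: Luche reduction, in which the cerium‑activated hard borohydride adds 1,2 to the cross‑conjugated dienone; the symmetric product has no stereocentre.

Step 2
Reactants: 2 2,6‑dimethylhepta‑2,5‑dien‑4‑ol
Product: 4 ethyl (E)‑3,3,7‑trimethylocta‑4,6‑dienoate, via ketene acetal 3 (not isolated)
Conditions: MeC(OEt)3 (excess), EtCO2H (cat.), 135 °C, EtOH distilled off
Reagents that add atoms: triethyl orthoacetate, CC(OCC)(OCC)OCC
Why: Johnson–Claisen rearrangement, in which the chair [3,3] shift of the ketene acetal bonds the acetate carbon to the dimethyl‑substituted alkene terminus (the future C8 with its two methyl groups) and leaves the second isobutenyl group as an (E)‑configured conjugated diene because the large residue sits equatorial in the chair.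

Step 3
Reactants: 4 ethyl (E)‑3,3,7‑trimethylocta‑4,6‑dienoate
Product: 5 (E)‑3,3,7‑trimethylocta‑4,6‑dienoic acid
Conditions: LiOH·H2O, THF/MeOH/H2O, 50 °C; then 1 M HCl
Reagents that add atoms: lithium hydroxide, [Li+].[OH-]
Why: ester saponification by hydroxide, with no stereocentre involved and the diene untouched by base.

Step 4
Reactants: 6 3‑acetyldihydrofuran‑2(3H)‑one (α‑acetyl‑γ‑butyrolactone), 7 D‑valine tert‑butyl ester hydrochloride
Product: 8 tert‑butyl N‑[(Z)‑1‑(2‑oxodihydrofuran‑3(2H)‑ylidene)ethyl]‑D‑valinate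
Conditions: Et3N, 4 Å molecular sieves, PhMe, 60 °C
Reagents that add atoms: none
Why: condensation of the acetyl ketone with the primary amine gives the hydrogen‑bonded (Z)‑enamino lactone (a vinylogous carbamate), the valine centre staying untouched.

Step 5
Reactants: 8 tert‑butyl N‑[(Z)‑1‑(2‑oxodihydrofuran‑3(2H)‑ylidene)ethyl]‑D‑valinate
Product: 10 (S)‑3‑acetyl‑3‑(3‑methylbut‑2‑enyl)dihydrofuran‑2(3H)‑one, via ketimine 9 (not isolated)
Conditions: LiN(i‑Pr)2, PhMe, HMPA, −78 °C; prenyl bromide; then AcOH, NaOAc, H2O, THF, 23 °C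
Reagents that add atoms: prenyl bromide, CC(C)=CCBr; water, O
Why: auxiliary‑controlled chiral‑enamine alkylation of a β‑keto lactone, in which the chelated lithio‑enamine is C‑alkylated by the allylic bromide on the face selected by the valine residue in PhMe/HMPA and so sets the quaternary C5 centre, after which mild aqueous acid hydrolyses the non‑conjugated ketimine and returns the auxiliary.

Step 6
Reactants: 10 (S)‑3‑acetyl‑3‑(3‑methylbut‑2‑enyl)dihydrofuran‑2(3H)‑one, 5 (E)‑3,3,7‑trimethylocta‑4,6‑dienoic acid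
Product: 12 (S)‑3‑[(6E)‑5,5,9‑trimethyl‑3‑oxodeca‑6,8‑dienoyl]‑3‑(3‑methylbut‑2‑enyl)dihydrofuran‑2(3H)‑one, via acid chloride 11 (not isolated)
Conditions: 5, (COCl)2, DMF (cat.), CH2Cl2, 0 → 23 °C, evaporate; then 10, MgBr2·OEt2, i‑Pr2NEt, CH2Cl2, 0 → 23 °C
Reagents that add atoms: none
Why: soft‑enolisation Claisen acylation, in which magnesium‑chelated enolisation of the only enolisable position (the acetyl CH3, the future C3) and C‑acylation by the acid chloride give the β‑diketone while the quaternary C5 cannot epimerise.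

Step 7
Reactants: 12 (S)‑3‑[(6E)‑5,5,9‑trimethyl‑3‑oxodeca‑6,8‑dienoyl]‑3‑(3‑methylbut‑2‑enyl)dihydrofuran‑2(3H)‑one
Product: 13 (S)‑3‑[(2E,6E)‑3‑methoxy‑5,5,9‑trimethyldeca‑2,6,8‑trienoyl]‑3‑(3‑methylbut‑2‑enyl)dihydrofuran‑2(3H)‑one
Conditions: HC(OMe)3, MeOH, PPTS (cat.), 40 °C
Reagents that add atoms: trimethyl orthoformate, COC(OC)OC
Why: acid‑catalysed enol ether formation through the dimethyl ketal of the less hindered carbonyl (C2, flanked by two CH2 groups, whereas C4 sits on the quaternary C5), which should give the (E)‑β‑methoxy enone in which C1 and C4 are cis as the ring closure needs.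

Step 8
Reactants: 13 (S)‑3‑[(2E,6E)‑3‑methoxy‑5,5,9‑trimethyldeca‑2,6,8‑trienoyl]‑3‑(3‑methylbut‑2‑enyl)dihydrofuran‑2(3H)‑one
Product: 14 6‑(2‑hydroxyethyl)‑3‑methoxy‑6‑(3‑methylbut‑2‑enyl)‑4‑[(3E)‑2,6‑dimethylhepta‑3,5‑dien‑2‑yl]cyclohex‑2‑ene‑1,5‑dione (ring B; C5 as in the target; C1 epimers)
Conditions: LiN(SiMe3)2 (2.5 equiv), THF, −78 → 23 °C; AcOH
Reagents that add atoms: none
Why: Dieckmann‑type intramolecular Claisen condensation, in which reversible γ‑deprotonation at C1 (no α'‑hydrogen exists) gives the extended enolate of the vinylogous ester, C1 attacks the lactone carbonyl C9 in a 6‑exo‑trig closure of ring B, ring opening frees the 2‑hydroxyethyl arm and deprotonation of the acidic C1–H of the product drives the equilibrium, C1 being formed as an inconsequential epimer mixture.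

Step 9
Reactants: 14 ring B alcohol
Product: 15 2‑[(1S)‑4‑methoxy‑1‑(3‑methylbut‑2‑enyl)‑3‑[(3E)‑2,6‑dimethylhepta‑3,5‑dien‑2‑yl]‑2,6‑dioxocyclohex‑4‑enyl]acetaldehyde (C5 of the target as in the target; C1 epimers)
Conditions: 1,1,1‑triacetoxy‑1,2‑benziodoxol‑3(1H)‑one (periodinane), NaHCO3, CH2Cl2, 0 → 23 °C
Reagents that add atoms: none
Why: periodinane oxidation of the primary alcohol to the aldehyde under buffered conditions that leave the enol ether, the diene and the ketones alone.

Step 10
Reactants: 15 ring B aldehyde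
Product: 16 2‑methoxy‑8,8‑dimethyl‑5,7‑bis(3‑methylbut‑2‑enyl)‑4,9‑dioxobicyclo[3.3.1]non‑2‑ene‑6‑carbaldehyde (C1, C5, C7 as in the target; C7 prenyl exo; C6 formyl equatorial and trans to it)
Conditions: (2R,5R)‑5‑benzyl‑2‑tert‑butyl‑3‑methylimidazolidin‑4‑one·TFA (20 mol%), [Ir(ppy)2(dtbbpy)]PF6 (1 mol%), 2,4,6‑triisopropylbenzenethiol (10 mol%), DME, H2O (3 equiv), blue LEDs, 23 °C
Reagents that add atoms: none
Why: Proposed new method: the amine condenses with the aldehyde to the enamine of the C5 arm, the photoexcited trivalent iridium complex oxidises it to a three‑π‑electron enaminyl radical cation, C6 of this electrophilic radical adds to C7 (the free terminus of the electron‑rich 1,1‑dimethylbutadiene on C1), the allyl radical takes a hydrogen atom from the thiol at C1' to leave the prenyl group on C7, the thiyl radical is reduced by divalent iridium and hydrolysis of the iminium ion returns the amine. The closest known reaction type is the photoredox, enamine and thiol triple‑catalytic intramolecular α‑alkylation of aldehydes with tethered simple olefins; a 1,3‑diene as acceptor and closure onto a bridged ring are the extensions proposed. Ring A closes in the 6‑exo‑trig mode through a chair in which the CH2 arm on C5 and the CMe2 arm on C1 stand cis and 1,3‑diaxial on ring B, so that the bicyclo[3.3.1]nonane forms in this one bond. C7 is set by the chair, with the dienyl residue equatorial (exo) because the endo position is blocked by C3 of ring B; C1 is set because only the epimer with its arm cis to C6 can close while the epimers interconvert through the enol of the C9/C1/C2 unit under the amine salt; the C6 formyl group ends equatorial and is removed in step 11; the absolute sense is relayed from C5. The step needs 6‑exo closure to outrun a 1,2‑acyl shift of the C6 radical to C4 or C9 and needs hydrogen delivery to C1' and not to C3'; the first is secured by the delocalised, electrophilic character of the enaminyl radical cation (mismatched with a carbonyl carbon, matched with the diene terminus, which gives an allyl radical), the second by the reversible thiol/thiyl exchange that funnels the allyl radical to the more stable trisubstituted alkene.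

Step 11
Reactants: 16 bicyclic aldehyde
Product: 17 2‑methoxy‑8,8‑dimethyl‑5,7‑bis(3‑methylbut‑2‑enyl)bicyclo[3.3.1]non‑2‑ene‑4,9‑dione (C1, C5, C7 as in the target)
Conditions: RhCl(PPh3)3 (1.1 equiv), PhCN, 130 °C
Reagents that add atoms: none
Why: Tsuji–Wilkinson decarbonylation, in which oxidative addition of the formyl C–H bond to monovalent rhodium, CO migration and C–H reductive elimination with retention remove the temporary activating group and leave C6 as CH2 without touching C5 or C7.

Step 12
Reactants: 17 bicyclic vinylogous ester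
Product: 19 2‑methoxy‑8,8‑dimethyl‑5,7‑bis(3‑methylbut‑2‑enyl)‑3‑[3‑methyl‑3‑(triethylsilyloxy)butyl]bicyclo[3.3.1]non‑2‑ene‑4,9‑dione, via lithium alkoxide 18 (not isolated)
Conditions: lithium 2,2,6,6‑tetramethylpiperidide (1.3 equiv), THF, −78 °C; BF3·OEt2, 2,2‑dimethyloxetane, −78 °C; then Et3SiOTf, −78 → 0 °C
Reagents that add atoms: 2,2‑dimethyloxetane, CC1(C)CCO1; triethylsilyl trifluoromethanesulfonate, CC[Si](CC)(CC)OS(=O)(=O)C(F)(F)F
Why: directed α‑lithiation of the vinylogous ester at the vinylic C3–H (flanked by the methoxy‑bearing C2 and the C4 carbonyl) and BF3‑promoted SN2 opening of the oxetane at its unsubstituted CH2 install the 3‑hydroxy‑3‑methylbutyl chain, whose alkoxide is silylated in the same flask so that it cannot displace methoxide at C2, and no stereocentre is formed.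

Step 13
Reactants: 19 C3‑alkylated silyl ether, 20 (R)‑2‑methylbutanoic acid
Product: 22 1‑[(R)‑2‑methylbutanoyl] derivative of 19 (C1, C5, C7 as in the target), via (R)‑2‑methylbutanoyl chloride 21 (not isolated)
Conditions: 20, (COCl)2, DMF (cat.), CH2Cl2, 0 → 23 °C, evaporate; 19, lithium 2,2,6,6‑tetramethylpiperidide (1.5 equiv), THF, −78 °C; then 21, −78 °C
Reagents that add atoms: none
Why: bridgehead lithiation and acylation, in which C1–H is the only acidic C–H left (beside the C9 ketone and at the γ‑position of the vinylogous ester), the pyramidal bridgehead carbanion cannot invert and should be C‑acylated at −78 °C faster than the acid chloride is enolised, so that the C1 configuration and the (R)‑centre of the acyl group are retained.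

Step 14
Reactants: 22 C1‑acylated vinylogous methyl ester
Product: 24 target compound CNP0326306.1, via triethylsilyl ether of the target enol 23 (not isolated)
Conditions: LiCl (10 equiv), DMSO, 120 °C; then 1 M HCl, THF, 0 → 23 °C
Reagents that add atoms: none
Why: Krapcho‑type SN2 demethylation of the vinylogous methyl ester by chloride followed by acid hydrolysis of the tertiary silyl ether reveals the enolised trione and the tertiary alcohol, the silyl group being kept until after demethylation so that the hydroxyl cannot close a pyran onto C2, and the neutral and then mildly acidic conditions leave the acyl α‑centre and the prenyl groups intact.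

**Compound list**
1 | phorone (2,6‑dimethylhepta‑2,5‑dien‑4‑one) | CC(C)=CC(=O)C=C(C)C | starting material
2 | 2,6‑dimethylhepta‑2,5‑dien‑4‑ol | CC(C)=CC(O)C=C(C)C | intermediate
3 | 4‑[(1‑ethoxyethenyl)oxy]‑2,6‑dimethylhepta‑2,5‑diene (ketene acetal) | C=C(OCC)OC(C=C(C)C)C=C(C)C | intermediate
4 | ethyl (E)‑3,3,7‑trimethylocta‑4,6‑dienoate | CCOC(=O)CC(C)(C)/C=C/C=C(C)C | intermediate
5 | (E)‑3,3,7‑trimethylocta‑4,6‑dienoic acid | OC(=O)CC(C)(C)/C=C/C=C(C)C | intermediate
6 | 3‑acetyldihydrofuran‑2(3H)‑one (racemic, enolisable) | CC(=O)C1CCOC1=O | starting material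
7 | D‑valine tert‑butyl ester hydrochloride | Cl.CC(C)[C@@H](N)C(=O)OC(C)(C)C | starting material
8 | tert‑butyl N‑[(Z)‑1‑(2‑oxodihydrofuran‑3(2H)‑ylidene)ethyl]‑D‑valinate | C/C(N[C@H](C(C)C)C(=O)OC(C)(C)C)=C1\CCOC1=O | intermediate
9 | tert‑butyl N‑{1‑[(S)‑3‑(3‑methylbut‑2‑enyl)‑2‑oxotetrahydrofuran‑3‑yl]ethylidene}‑D‑valinate | CC(=N[C@H](C(C)C)C(=O)OC(C)(C)C)[C@]1(CC=C(C)C)CCOC1=O | intermediate
10 | (S)‑3‑acetyl‑3‑(3‑methylbut‑2‑enyl)dihydrofuran‑2(3H)‑one | CC(=O)[C@]1(CC=C(C)C)CCOC1=O | intermediate
11 | (E)‑3,3,7‑trimethylocta‑4,6‑dienoyl chloride | ClC(=O)CC(C)(C)/C=C/C=C(C)C | intermediate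
12 | (S)‑3‑[(6E)‑5,5,9‑trimethyl‑3‑oxodeca‑6,8‑dienoyl]‑3‑(3‑methylbut‑2‑enyl)dihydrofuran‑2(3H)‑one (drawn as diketone) | CC(C)=C/C=C/C(C)(C)CC(=O)CC(=O)[C@]1(CC=C(C)C)CCOC1=O | intermediate
13 | (S)‑3‑[(2E,6E)‑3‑methoxy‑5,5,9‑trimethyldeca‑2,6,8‑trienoyl]‑3‑(3‑methylbut‑2‑enyl)dihydrofuran‑2(3H)‑one | CC(C)=C/C=C/C(C)(C)C/C(OC)=C\C(=O)[C@]1(CC=C(C)C)CCOC1=O | intermediate
14 | 6‑(2‑hydroxyethyl)‑3‑methoxy‑6‑(3‑methylbut‑2‑enyl)‑4‑[(3E)‑2,6‑dimethylhepta‑3,5‑dien‑2‑yl]cyclohex‑2‑ene‑1,5‑dione (C5 as in the target; C1 epimers) | OCC[C@@]1(CC=C(C)C)C(=O)C=C(OC)C(C(C)(C)/C=C/C=C(C)C)C1=O | intermediate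
15 | 2‑[(1S)‑4‑methoxy‑1‑(3‑methylbut‑2‑enyl)‑3‑[(3E)‑2,6‑dimethylhepta‑3,5‑dien‑2‑yl]‑2,6‑dioxocyclohex‑4‑enyl]acetaldehyde (C1 epimers) | O=CC[C@@]1(CC=C(C)C)C(=O)C=C(OC)C(C(C)(C)/C=C/C=C(C)C)C1=O | intermediate
16 | 2‑methoxy‑8,8‑dimethyl‑5,7‑bis(3‑methylbut‑2‑enyl)‑4,9‑dioxobicyclo[3.3.1]non‑2‑ene‑6‑carbaldehyde (C1, C5, C7 as in the target; formyl equatorial) | [C@H]12C(OC)=CC(=O)[C@](CC=C(C)C)([C@H](C=O)[C@@H](CC=C(C)C)C1(C)C)C2=O | intermediate
17 | 2‑methoxy‑8,8‑dimethyl‑5,7‑bis(3‑methylbut‑2‑enyl)bicyclo[3.3.1]non‑2‑ene‑4,9‑dione (C1, C5, C7 as in the target) | [C@H]12C(OC)=CC(=O)[C@](CC=C(C)C)(C[C@@H](CC=C(C)C)C1(C)C)C2=O | intermediate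
18 | lithium alkoxide of the 3‑(3‑hydroxy‑3‑methylbutyl) derivative of 17 | [Li+].[C@H]12C(OC)=C(CCC(C)(C)[O-])C(=O)[C@](CC=C(C)C)(C[C@@H](CC=C(C)C)C1(C)C)C2=O | intermediate
19 | 2‑methoxy‑8,8‑dimethyl‑5,7‑bis(3‑methylbut‑2‑enyl)‑3‑[3‑methyl‑3‑(triethylsilyloxy)butyl]bicyclo[3.3.1]non‑2‑ene‑4,9‑dione | [C@H]12C(OC)=C(CCC(C)(C)O[Si](CC)(CC)CC)C(=O)[C@](CC=C(C)C)(C[C@@H](CC=C(C)C)C1(C)C)C2=O | intermediate
20 | (R)‑2‑methylbutanoic acid | CC[C@@H](C)C(=O)O | starting material
21 | (R)‑2‑methylbutanoyl chloride | CC[C@@H](C)C(=O)Cl | intermediate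
22 | 1‑[(R)‑2‑methylbutanoyl] derivative of 19 | CC[C@@H](C)C(=O)[C@]12C(OC)=C(CCC(C)(C)O[Si](CC)(CC)CC)C(=O)[C@](CC=C(C)C)(C[C@@H](CC=C(C)C)C1(C)C)C2=O | intermediate
23 | triethylsilyl ether of the target (enolised trione) | CC[C@@H](C)C(=O)[C@]12C(=O)C(CCC(C)(C)O[Si](CC)(CC)CC)=C(O)[C@](CC=C(C)C)(C[C@@H](CC=C(C)C)C1(C)C)C2=O | intermediate
24 | CNP0326306.1 | CC[C@@H](C)C(=O)[C@]12C(=O)C(CCC(C)(C)O)=C(O)[C@](CC=C(C)C)(C[C@@H](CC=C(C)C)C1(C)C)C2=O | target

**Total step count:** 14. **Longest linear sequence:** 12 steps (steps 1–3, then 6–14).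

**Steps most likely to fail**

Step 10 (proposed new method). The enaminyl radical cation may be returned to the enamine, by back electron transfer or by hydrogen transfer from the thiol, before ring B reaches the 1,3‑diaxial conformer. Hydrogen may also be delivered to the tertiary terminus of the allyl radical, which misplaces the alkene, and the thiol may be consumed by addition to the diene. Fallback with known chemistry, setting out from 15 and returning at 16: amine‑catalysed α‑selenenylation of 15 with N‑(phenylselanyl)phthalimide should give the α‑(phenylselanyl) aldehyde F1. Slow addition of (Me3Si)3SiH and AIBN in toluene at 80 °C then abstracts selenium in a chain process, and the stabilised α‑formyl radical at C6 closes 6‑exo onto the diene and is reduced by the silane to 16. This replaces the catalytic redox cycle by a stoichiometric radical chain from a preformed radical precursor.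

Step 13. Acyl transfer to the hindered, strongly basic bridgehead carbanion beside the quaternary C8 may lose to proton transfer from the α‑C–H of the acid chloride, which forms a ketene, returns 19 and erodes the (R) centre. Fallback, setting out from 19 and returning at 22: the bridgehead anion is trapped with I2 as the bridgehead iodide F2. Iodine–magnesium exchange with i‑PrMgCl·LiCl gives the less basic bridgehead organomagnesium species, which is acylated by (R)‑N‑methoxy‑N,2‑dimethylbutanamide F3 (from 20, carbonyldiimidazole and MeNHOMe·HCl) to give 22.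

Step 8. The γ‑carbanion at C1, flanked by the quaternary C8, may fail to reach the hindered lactone carbonyl because the extended enolate rests in a rotamer that places C5 away from C1, and reprotonation then only returns 13. Fallback, setting out from 12 and returning at 14: enol ether formation and ring closure are exchanged. With LiN(i‑Pr)2 (3.3 equiv) 12 forms the dianion of the free β‑diketone, whose terminal carbanion C1 closes onto the lactone in a polyketide‑type Claisen cyclisation to give the hydroxyethyl trione F4. HC(OMe)3, MeOH and PPTS then form the enol ether at C2, the carbonyl that is not flanked by the quaternary C5, to give 14.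

**Further compounds**
F1 | step 10 | 2‑(phenylselanyl) derivative of aldehyde 15 (selenium on C6) | O=CC([Se]c1ccccc1)[C@@]1(CC=C(C)C)C(=O)C=C(OC)C(C(C)(C)/C=C/C=C(C)C)C1=O
F2 | step 13 | 1‑iodo derivative of 19 (bridgehead iodide) | I[C@]12C(OC)=C(CCC(C)(C)O[Si](CC)(CC)CC)C(=O)[C@](CC=C(C)C)(C[C@@H](CC=C(C)C)C1(C)C)C2=O
F3 | step 13 | (R)‑N‑methoxy‑N,2‑dimethylbutanamide | CC[C@@H](C)C(=O)N(C)OC
F4 | step 8 | 6‑(2‑hydroxyethyl)‑6‑(3‑methylbut‑2‑enyl)‑4‑[(3E)‑2,6‑dimethylhepta‑3,5‑dien‑2‑yl]cyclohexane‑1,3,5‑trione (C5 as in the target; C1 epimers) | OCC[C@@]1(CC=C(C)C)C(=O)CC(=O)C(C(C)(C)/C=C/C=C(C)C)C1=O
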